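Set the flask on a ladder of times, starting from the amber run at 12.0 h: substrate reads 1% of the charge and product reads 16%. The other 83.0% of the amber charge shows in neither reading, so substrate loss and product formation are timed apart.

| flask | substrate | coupling partner | free catalyst | second catalyst | impurity | added ligand | remark |
|---|---|---|---|---|---|---|---|
| amber | 0.23 M | 1.2 equiv | 0.083 mol% | 0.05 mol% | 93 µM | 0.67 mM | run made earlier |
| grey | 0.90 M | 1.2 equiv | 0.083 mol% | 0.05 mol% | 93 µM | 0.67 mM | run made earlier |
| flask | 0.45 M | 1.20 equiv | 0.083 mol% | 0.05 mol% | 93 µM | 0.67 mM |  |

- amber (time / h: product / %, substrate / %): 4.00: 2, 24; 12.0: 16, 1; 25.0: 27, 2; 40.0: 45, 0; 48.0: 52, 1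
- grey (time / h: product / %, substrate / %): 10.0: 94, 1; 20.0: 99, 0; 30.0: 103, 1; 40.0: 101, 0; 48.0: 100, 0

(scatter of a reading: 2 percentage points)

- factor on the rate of making product when 30% of the substrate are converted if free catalyst is charged twice over
- factor on the rate when 30% of the substrate are converted if free catalyst is charged at 0.015 mol% instead

- "the catalyst" is free catalyst with its forms; second catalyst is a second catalyst

The reckoning here is my own and assumes the following: the impurity removes second catalyst mole for mole before the earliest reading, substrate loss is pseudo-first-order with its constant in proportion to free catalyst, and the rate of making product goes with working second catalyst W. That leaves W = 22.0 µM in the amber run and 132 µM in the flask.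

Amber's 4.00 h reading gives a constant k = 0.357 h⁻¹, and its later product slope gives 2.30 mM h⁻¹. For the flask, with x = 30% and c the substrate charged:

- first rung, reaching x: t = ln(1/(1−x))/k, scaled by c, = 0.511 h
- product rate: ρ = 0.0138 M h⁻¹
- second rung, turning x·c into product: τ = x·c/ρ = 9.78 h

The rungs lie 1.28 powers of ten apart, t being shorter than τ. Hence in the flask the head start H = t/τ, the share of the converted substrate already product when x is reached, is 0.0522.

In this reckoning free catalyst moves the clock t, while x stays where it is. If the flask's rate follows the material in between, x·c(1−H), doubling gives (1−H/2)/(1−H) = 1.03. In the flask at 0.015 mol%, H grows to 0.289 and the factor is 0.750.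

The forecast gives 20 (6 to 60) on doubling, which differs from the reckoning above, and 0.9 (0.15 to 1.1) at the lower charge, with the words “so this is a threshold rather than a kinetic order”.

    coupling partner + catalyst intermediate → second catalyst + product (k = 860 M⁻¹ h⁻¹)
    free catalyst + added ligand ⇌ idle complex, settled at all times (K = 510 M⁻¹)
    substrate + free catalyst → free catalyst + open intermediate (k = 2400 M⁻¹ h⁻¹)
    second catalyst + impurity → spent catalyst (k = 5.60 × 10⁵ M⁻¹ h⁻¹)
    second catalyst + open intermediate ⇌ catalyst intermediate (K = 39.0 M⁻¹, k = 2600 M⁻¹ h⁻¹)

The flask gives 1.02 on doubling and 0.824 at the lower charge. At 5.00 h the flask holds 63.9% of its substrate as open intermediate against 32.9% as product. With the flask's rate 0.0234 M h⁻¹ at 0.516 h, H for the flask is 0.0894. In the grey run, an estimate from the average rate read up to 10.0 h and t scaled by c puts H at 0.0801.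

The readings are simulated with made-up constants, noise included.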